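**Plan**

1. Numbering follows the isochromene core: ring A = O2, C1, C8a, C4a, C4, C3; ring B = C4a, C5, C6, C7, C8, C8a. The same labels are used for the carbons of all intermediates.
2. Retrosynthetic cuts, in order: O2–C3 (ring A), C3–propenyl, then C8–C8a and C4a–C5 (ring B), then C7–C6 together with a temporary C8–C5 bond (a four-membered ring), and last the ester C7–O bond.
3. Enabling feature: the tetrasubstituted enone C8(=O)–C8a=C4a of ring B, closed through C5, C6 and C7, is a cyclobutanone (C8, C7, C6, C5) into whose C8–C5 bond the two alkyne carbons C8a and C4a have been inserted.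
4. Forward order: aryl acid, lactate ester, ketene [2+2] to the cyclobutanone, nickel ring expansion with a silyl-capped diyne (ring B), alkyne unmasking and propenyl coupling, desilylation, and ring A last by 6-endo closure of O2 onto C3.
5. Stereochemistry: C6 is set by a chiral 1-arylethyl vinyl ether (face control in the [2+2]), C7 is set relative to C6 in the same step, and both pass through the ring expansion untouched; the (E)-alkene comes from (E)-1-bromopropene.

Key step: step 12

Remark: the lactate stereocentre is erased when the ketene forms, so benzyl (S)-lactate is used only because it is the common commercial form.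
Remark (assumption): the sense of face control is taken from the usual model for ketene additions to 1-arylethyl enol ethers (s-trans enol ether, carbinol C–H in the plane, attack anti to the aryl ring), which assigns the (R)-auxiliary to the (3R) adduct; were the sense opposite, the equally available (S)-alcohol would take its place.
Shorthand: ArCO2 = 2-methoxy-6-methyl-4-(triisopropylsilyloxy)benzoyloxy.

**Route**

Step 1
Reactants: 1 2,4-dihydroxy-6-methylbenzaldehyde
Product: 2 2-hydroxy-6-methyl-4-(triisopropylsilyloxy)benzaldehyde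
Conditions: i-Pr3SiCl (1.05 equiv), imidazole, CH2Cl2, 0 °C to rt
Reagents that add atoms: chlorotriisopropylsilane, CC(C)[Si](Cl)(C(C)C)C(C)C
Why: Silyl ether formation at a phenol: the 2-hydroxyl is tied up in a hydrogen bond to the formyl group and is flanked by it, so the bulky chlorosilane should take the free 4-hydroxyl only.

Step 2
Reactants: 2 2-hydroxy-6-methyl-4-(triisopropylsilyloxy)benzaldehyde
Product: 3 2-methoxy-6-methyl-4-(triisopropylsilyloxy)benzaldehyde
Conditions: MeI, K2CO3, acetone, 50 °C
Reagents that add atoms: iodomethane, CI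
Why: Williamson O-methylation of the remaining phenol once its hydrogen bond is broken by deprotonation; an aryl triisopropylsilyl ether should survive dry carbonate in acetone.

Step 3
Reactants: 3 2-methoxy-6-methyl-4-(triisopropylsilyloxy)benzaldehyde
Product: 4 2-methoxy-6-methyl-4-(triisopropylsilyloxy)benzoic acid
Conditions: NaClO2, NaH2PO4, 2-methyl-2-butene, t-BuOH/H2O, rt
Reagents that add atoms: sodium chlorite, [Na+].[O-]Cl=O
Why: Pinnick oxidation turns the hindered, electron-rich aldehyde into the acid under buffered conditions that leave the aryl silyl ether alone, the alkene scavenging the hypochlorous acid that would otherwise chlorinate the ring.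

Step 4
Reactants: 4 2-methoxy-6-methyl-4-(triisopropylsilyloxy)benzoic acid; 5 benzyl (S)-lactate
Product: 6 benzyl (R)-2-(ArCO2)propanoate
Conditions: PPh3, diisopropyl azodicarboxylate, THF, 0 °C to rt
Reagents that add atoms: none
Why: Mitsunobu esterification, in which the carboxylate displaces the phosphonium-activated hydroxyl of the lactate in an SN2 step so that the shielded 2,6-disubstituted carbonyl carbon never has to be attacked; the inversion to (R) is without consequence because this centre becomes sp2 in step 7.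

Step 5
Reactants: 6 benzyl (R)-2-(ArCO2)propanoate
Product: 7 (R)-2-(ArCO2)propanoic acid
Conditions: H2 (1 atm), Pd/C (10%), EtOAc, rt
Reagents that add atoms: none
Why: Hydrogenolysis of the benzyl ester over palladium frees the carboxylic acid without touching the aryl silyl ether or the aroate.

Step 6
Reactants: 8 (R)-1-(2,4,6-triisopropylphenyl)ethanol; 9 vinyl acetate
Product: 10 (R)-1-(2,4,6-triisopropylphenyl)ethyl vinyl ether
Conditions: [Ir(cod)Cl]2 (1 mol%), Na2CO3 (0.6 equiv), toluene, 100 °C
Reagents that add atoms: none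
Why: Iridium-catalysed transfer vinylation of an alcohol with vinyl acetate (the monovalent iridium alkoxide adds to the vinyl ester and acetate is expelled), which breaks only the O–H bond and so keeps the (R) carbinol centre.

Step 7
Reactants: 7 (R)-2-(ArCO2)propanoic acid; 10 (R)-1-(2,4,6-triisopropylphenyl)ethyl vinyl ether
Product: 13 (2S,3R)-2-(ArCO2)-2-methyl-3-[(R)-1-(2,4,6-triisopropylphenyl)ethoxy]cyclobutanone, via acid chloride 11 (not isolated), via acyloxy(methyl)ketene 12 (not isolated)
Conditions: (COCl)2, DMF (cat.), CH2Cl2, 0 °C to rt, evaporation; then slow addition to 10 (2 equiv) and Et3N in toluene, 80 °C; diastereomers separated on silica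
Reagents that add atoms: none
Why: Dehydrochlorination of the acid chloride gives the acyloxy(methyl)ketene, which adds to the electron-rich vinyl ether in a thermal ketene–enol ether [2+2] cycloaddition (carbonyl carbon C8 to the CH2 terminus C5, C7 to C6); C6 is set by the auxiliary, whose aryl ring shields one face of the s-trans enol ether, and C7 is set relative to C6 by the preference of the carbon substituent of an unsymmetrical ketene (methyl, as with alkyl(halo)ketenes) for the side of the alkene substituent, which puts the ester oxygen trans to the ether oxygen, the diastereomers being separable.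

Step 8
Reactants: 13 (2S,3R)-2-(ArCO2)-2-methyl-3-[(R)-1-(2,4,6-triisopropylphenyl)ethoxy]cyclobutanone
Product: 14 (2S,3R)-2-(ArCO2)-3-hydroxy-2-methylcyclobutanone
Conditions: CF3CO2H, CH2Cl2, 0 °C, short contact; aq. NaHCO3
Reagents that add atoms: none
Why: Acidolysis of a benzylic ether through the stabilised 1-arylethyl cation (SN1), which should be much faster than any acid-induced opening of the four-membered ring and leaves the ester, the aryl silyl ether and both stereocentres untouched.

Step 9
Reactants: 14 (2S,3R)-2-(ArCO2)-3-hydroxy-2-methylcyclobutanone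
Product: 15 (2S,3R)-2-(ArCO2)-2-methyl-3-(triethylsilyloxy)cyclobutanone
Conditions: Et3SiOSO2CF3, 2,6-lutidine, CH2Cl2, −78 °C
Reagents that add atoms: triethylsilyl trifluoromethanesulfonate, CC[Si](CC)(CC)OS(=O)(=O)C(F)(F)F
Why: Silylation of a secondary alcohol with a silyl triflate and a hindered pyridine at low temperature, non-nucleophilic and only weakly basic conditions under which the β-hydroxy cyclobutanone should neither open by retro-aldol cleavage nor eliminate.

Step 10
Reactants: 16 1,4-bis(trimethylsilyl)buta-1,3-diyne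
Product: 18 5-(trimethylsilyl)penta-2,4-diyn-1-ol, via lithium 4-(trimethylsilyl)buta-1,3-diynide 17 (not isolated)
Conditions: MeLi·LiBr (1.0 equiv), THF, rt; then (CH2O)n, −78 °C to rt; aq. NH4Cl
Reagents that add atoms: paraformaldehyde (as formaldehyde), C=O
Why: Methyllithium removes one of the two equivalent alkynyl silyl groups (attack at silicon, loss of tetramethylsilane), and the resulting lithium diynide adds to formaldehyde in a 1,2-addition.

Step 11
Reactants: 18 5-(trimethylsilyl)penta-2,4-diyn-1-ol
Product: 19 tert-butyldimethyl[5-(trimethylsilyl)penta-2,4-diynyloxy]silane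
Conditions: t-BuMe2SiCl, imidazole, CH2Cl2, rt
Reagents that add atoms: tert-butyldimethylsilyl chloride, CC(C)(C)[Si](C)(C)Cl
Why: Routine silylation of a primary propargylic alcohol.

Step 12
Reactants: 15 (2S,3R)-2-(ArCO2)-2-methyl-3-(triethylsilyloxy)cyclobutanone; 19 tert-butyldimethyl[5-(trimethylsilyl)penta-2,4-diynyloxy]silane
Product: 20 (5R,6S)-6-(ArCO2)-2-[(tert-butyldimethylsilyloxy)methyl]-6-methyl-5-(triethylsilyloxy)-3-[(trimethylsilyl)ethynyl]cyclohex-2-en-1-one
Conditions: Ni(cod)2 (10 mol%), P(c-C6H11)3 (20 mol%), toluene, 100 °C; 19 (2 equiv) added slowly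
Reagents that add atoms: none
Why: Zerovalent nickel couples the C8 carbonyl of 15 with the less hindered triple bond of 19 oxidatively to a spiro oxanickelacyclopentene (C8–C8a formed, nickel on C4a); β-carbon elimination then opens the strained ring at C8–C5 to a seven-membered nickelacycle, and C(sp3)–C(sp2) reductive elimination forms C4a–C5. The closest known reaction is the nickel-catalysed intermolecular insertion of internal alkynes into cyclobutanones to give cyclohex-2-enones. Ring B is the only ring closed; it arises by two-carbon ring expansion (a formal [4+2]) whose closing event is the reductive elimination from the seven-membered metallacycle. No stereocentre is created: C6 and C7 are spectators, C7 is quaternary and cannot epimerise, and no bond to C6 is broken. The step needs cleavage on the CH2 side (the fully substituted, acyloxy-bearing C7 is shielded), the alkynyl group on the nickel-bound carbon so that the CH2OSi-bearing carbon bonds to C8 (conjugative stabilisation of the alkenyl–nickel bond, as in nickel couplings of carbonyl compounds with conjugated enynes and diynes), and reaction at the propargylic-ether triple bond only (the trimethylsilyl cap blocks the other one). Reductive elimination also has to outrun β-silyloxy elimination at C6, which the bulky electron-rich phosphine and the poor nickel affinity of a hindered silyl ether oxygen should favour.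

Step 13
Reactants: 20 (5R,6S)-6-(ArCO2)-2-[(tert-butyldimethylsilyloxy)methyl]-6-methyl-5-(triethylsilyloxy)-3-[(trimethylsilyl)ethynyl]cyclohex-2-en-1-one
Product: 21 (5R,6S)-6-(ArCO2)-2-[(tert-butyldimethylsilyloxy)methyl]-3-ethynyl-6-methyl-5-(triethylsilyloxy)cyclohex-2-en-1-one
Conditions: AgNO3 (10 mol%), acetone/H2O, rt, dark
Reagents that add atoms: none
Why: Silver-catalysed protodesilylation of an alkynyl trimethylsilane through the silver acetylide is specific for the C(sp)–Si bond and nearly neutral, so the three silyl ethers and the base-sensitive β-silyloxy ketone should survive.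

Step 14
Reactants: 21 (5R,6S)-6-(ArCO2)-2-[(tert-butyldimethylsilyloxy)methyl]-3-ethynyl-6-methyl-5-(triethylsilyloxy)cyclohex-2-en-1-one; 22 (E)-1-bromoprop-1-ene
Product: 23 (5R,6S)-6-(ArCO2)-2-[(tert-butyldimethylsilyloxy)methyl]-6-methyl-3-[(E)-pent-3-en-1-ynyl]-5-(triethylsilyloxy)cyclohex-2-en-1-one
Conditions: PdCl2(PPh3)2 (3 mol%), CuI (5 mol%), Et3N, THF, rt
Reagents that add atoms: none
Why: Sonogashira coupling of the terminal alkyne with the alkenyl bromide, which keeps the (E) geometry of the bromide; a tertiary amine is used because a secondary amine could add to the electrophilic ynenone.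

Step 15
Reactants: 23 (5R,6S)-6-(ArCO2)-2-[(tert-butyldimethylsilyloxy)methyl]-6-methyl-3-[(E)-pent-3-en-1-ynyl]-5-(triethylsilyloxy)cyclohex-2-en-1-one
Product: 24 (5R,6S)-5-hydroxy-6-(4-hydroxy-2-methoxy-6-methylbenzoyloxy)-2-(hydroxymethyl)-6-methyl-3-[(E)-pent-3-en-1-ynyl]cyclohex-2-en-1-one
Conditions: Bu4NF/AcOH (1:1, excess), THF, 0 °C to rt
Reagents that add atoms: none
Why: Fluoride cleaves the primary alkyl, secondary alkyl and aryl silyl ethers in one operation, and acetic acid buffers the medium so that the β-hydroxy ketone does not eliminate or undergo retro-aldol cleavage and the hindered ester stays in place.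

Step 16
Reactants: 24 (5R,6S)-5-hydroxy-6-(4-hydroxy-2-methoxy-6-methylbenzoyloxy)-2-(hydroxymethyl)-6-methyl-3-[(E)-pent-3-en-1-ynyl]cyclohex-2-en-1-one
Product: 25 (6R,7S)-6-hydroxy-7-methyl-8-oxo-3-[(E)-prop-1-enyl]-5,6,7,8-tetrahydro-1H-isochromen-7-yl 4-hydroxy-2-methoxy-6-methylbenzoate
Conditions: Ph3PAuCl (5 mol%), AgOSO2CF3 (5 mol%), CH2Cl2, rt
Reagents that add atoms: none
Why: Gold-catalysed cycloisomerisation (hydroalkoxylation of an alkyne): monovalent gold activates the triple bond, the C1 hydroxyl attacks C3, which is the carbon that carries the positive charge because it is the δ-position of the ynenone and bears the propenyl group, in a 6-endo-dig closure, and protodeauration leaves the C3=C4 enol ether, while the C6 hydroxyl and the phenol cannot reach the alkyne.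

**Compound list**

1 | 2,4-dihydroxy-6-methylbenzaldehyde | O=Cc1c(C)cc(O)cc1O | starting material
2 | 2-hydroxy-6-methyl-4-(triisopropylsilyloxy)benzaldehyde | O=Cc1c(C)cc(O[Si](C(C)C)(C(C)C)C(C)C)cc1O | intermediate
3 | 2-methoxy-6-methyl-4-(triisopropylsilyloxy)benzaldehyde | O=Cc1c(C)cc(O[Si](C(C)C)(C(C)C)C(C)C)cc1OC | intermediate
4 | 2-methoxy-6-methyl-4-(triisopropylsilyloxy)benzoic acid | OC(=O)c1c(C)cc(O[Si](C(C)C)(C(C)C)C(C)C)cc1OC | intermediate
5 | benzyl (S)-lactate | C[C@H](O)C(=O)OCc1ccccc1 | starting material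
6 | benzyl (R)-2-(ArCO2)propanoate | C[C@@H](OC(=O)c1c(C)cc(O[Si](C(C)C)(C(C)C)C(C)C)cc1OC)C(=O)OCc1ccccc1 | intermediate
7 | (R)-2-(ArCO2)propanoic acid | C[C@@H](OC(=O)c1c(C)cc(O[Si](C(C)C)(C(C)C)C(C)C)cc1OC)C(=O)O | intermediate
8 | (R)-1-(2,4,6-triisopropylphenyl)ethanol | C[C@@H](O)c1c(C(C)C)cc(C(C)C)cc1C(C)C | starting material
9 | vinyl acetate | C=COC(C)=O | starting material
10 | (R)-1-(2,4,6-triisopropylphenyl)ethyl vinyl ether | C=CO[C@H](C)c1c(C(C)C)cc(C(C)C)cc1C(C)C | intermediate
11 | (R)-2-(ArCO2)propanoyl chloride | C[C@@H](OC(=O)c1c(C)cc(O[Si](C(C)C)(C(C)C)C(C)C)cc1OC)C(Cl)=O | intermediate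
12 | (ArCO2)(methyl)ketene, 2-(ArCO2)prop-1-en-1-one | CC(OC(=O)c1c(C)cc(O[Si](C(C)C)(C(C)C)C(C)C)cc1OC)=C=O | intermediate
13 | (2S,3R)-2-(ArCO2)-2-methyl-3-[(R)-1-(2,4,6-triisopropylphenyl)ethoxy]cyclobutanone | O=C1[C@@](C)(OC(=O)c2c(C)cc(O[Si](C(C)C)(C(C)C)C(C)C)cc2OC)[C@H](O[C@H](C)c2c(C(C)C)cc(C(C)C)cc2C(C)C)C1 | intermediate
14 | (2S,3R)-2-(ArCO2)-3-hydroxy-2-methylcyclobutanone | O=C1[C@@](C)(OC(=O)c2c(C)cc(O[Si](C(C)C)(C(C)C)C(C)C)cc2OC)[C@H](O)C1 | intermediate
15 | (2S,3R)-2-(ArCO2)-2-methyl-3-(triethylsilyloxy)cyclobutanone | O=C1[C@@](C)(OC(=O)c2c(C)cc(O[Si](C(C)C)(C(C)C)C(C)C)cc2OC)[C@H](O[Si](CC)(CC)CC)C1 | intermediate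
16 | 1,4-bis(trimethylsilyl)buta-1,3-diyne | C[Si](C)(C)C#CC#C[Si](C)(C)C | starting material
17 | lithium 4-(trimethylsilyl)buta-1,3-diynide | [Li]C#CC#C[Si](C)(C)C | intermediate
18 | 5-(trimethylsilyl)penta-2,4-diyn-1-ol | C[Si](C)(C)C#CC#CCO | intermediate
19 | tert-butyldimethyl[5-(trimethylsilyl)penta-2,4-diynyloxy]silane | C[Si](C)(C)C#CC#CCO[Si](C)(C)C(C)(C)C | intermediate
20 | (5R,6S)-6-(ArCO2)-2-[(tert-butyldimethylsilyloxy)methyl]-6-methyl-5-(triethylsilyloxy)-3-[(trimethylsilyl)ethynyl]cyclohex-2-en-1-one | C[Si](C)(C)C#CC1=C(CO[Si](C)(C)C(C)(C)C)C(=O)[C@@](C)(OC(=O)c2c(C)cc(O[Si](C(C)C)(C(C)C)C(C)C)cc2OC)[C@H](O[Si](CC)(CC)CC)C1 | intermediate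
21 | (5R,6S)-6-(ArCO2)-2-[(tert-butyldimethylsilyloxy)methyl]-3-ethynyl-6-methyl-5-(triethylsilyloxy)cyclohex-2-en-1-one | C#CC1=C(CO[Si](C)(C)C(C)(C)C)C(=O)[C@@](C)(OC(=O)c2c(C)cc(O[Si](C(C)C)(C(C)C)C(C)C)cc2OC)[C@H](O[Si](CC)(CC)CC)C1 | intermediate
22 | (E)-1-bromoprop-1-ene | C/C=C/Br | starting material
23 | (5R,6S)-6-(ArCO2)-2-[(tert-butyldimethylsilyloxy)methyl]-6-methyl-3-[(E)-pent-3-en-1-ynyl]-5-(triethylsilyloxy)cyclohex-2-en-1-one | C/C=C/C#CC1=C(CO[Si](C)(C)C(C)(C)C)C(=O)[C@@](C)(OC(=O)c2c(C)cc(O[Si](C(C)C)(C(C)C)C(C)C)cc2OC)[C@H](O[Si](CC)(CC)CC)C1 | intermediate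
24 | (5R,6S)-5-hydroxy-6-(4-hydroxy-2-methoxy-6-methylbenzoyloxy)-2-(hydroxymethyl)-6-methyl-3-[(E)-pent-3-en-1-ynyl]cyclohex-2-en-1-one | C/C=C/C#CC1=C(CO)C(=O)[C@@](C)(OC(=O)c2c(C)cc(O)cc2OC)[C@H](O)C1 | intermediate
25 | (6R,7S)-6-hydroxy-7-methyl-8-oxo-3-[(E)-prop-1-enyl]-5,6,7,8-tetrahydro-1H-isochromen-7-yl 4-hydroxy-2-methoxy-6-methylbenzoate | C/C=C/C1=CC2=C(CO1)C(=O)[C@@](C)(OC(=O)c1c(C)cc(O)cc1OC)[C@H](O)C2 | target

**Count and risks**

Total steps: 16. Longest linear sequence: 13 steps (steps 1–5, 7–9, 12–16).

Steps most likely to fail: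

1. Step 12. What may go wrong: the diyne may be consumed by nickel-mediated oligomerisation or insert through its silyl-capped triple bond, and at the temperature the hindered ketone needs, β-silyloxy elimination from the alkylnickel intermediate may outrun reductive elimination. Fallback (sets out from 15, returns at 25): the diyne is replaced by a conjugated enyne, the class of alkyne that undergoes nickel oxidative cyclisation with carbonyl groups most readily and with the most reliable orientation, so that the insertion can be tried at lower temperature with a partner that has one triple bond only; ring A is then closed by cyclodehydration instead of alkyne hydroalkoxylation. This still relies on a nickel insertion and does not help if the cyclobutanone itself is the problem. Sonogashira coupling of commercial tert-butyldimethyl(prop-2-ynyloxy)silane with (Z)-1-bromo-2-ethoxyethene would give (Z)-tert-butyl[(5-ethoxypent-4-en-2-ynyl)oxy]dimethylsilane F1. Its nickel-catalysed insertion into 15 should give the ring B enone with a (Z)-2-ethoxyvinyl group on C4a F2, in which C3 is at the aldehyde level. Mild aqueous acid (oxalic acid, wet THF) would unmask the C3 aldehyde F3. Nozaki–Hiyama–Kishi addition of 22 (CrCl2, NiCl2 cat., DMF), which spares the ketone and the ester, would give the allylic alcohol F4 as a mixture of carbinol epimers, and Dess–Martin oxidation would give the propenyl ketone F5. Bu4NF/AcOH would then give the desilylated hydroxy ketone F6, which with pyridinium p-toluenesulfonate should close to the hemiketal (O2–C3) and lose water toward C4 to give 25.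

2. Step 7. What may go wrong: the hindered vinyl ether may react more slowly than the ketene dimerises, and face selectivity may be poor or of the opposite sense. Fallback (sets out from 7, returns at 15): the same acid chloride and ketene are generated and trapped with commercial triethyl(vinyloxy)silane, which is unhindered. This gives the trans cyclobutanone directly as the silyl ether but as a racemate, that is 15 together with its mirror image, the (2R,3S) cyclobutanone F7. The cis isomers are removed on silica and the enantiomers are separated by preparative chromatography on a chiral stationary phase; steps 6, 8 and 9 are then unnecessary.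

3. Step 16. What may go wrong: attack of the hydroxyl at C4 (5-exo closure), or gold- and acid-induced degradation of the dienol ether as it forms. Fallback (sets out from 24, returns at 25): ring A is closed by addition–elimination instead of π-acid catalysis. Pyrrolidine (1 equiv, THF, 0 °C) should add to the ynenone in the 1,6-sense at C3, giving the dienaminone F8 (drawn as the (E) isomer; the geometry is lost in the next operation). Acetic acid then converts it into the conjugated iminium ion, the C1 hydroxyl adds to C3 and pyrrolidine is expelled, which gives 25.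

**Further compounds**

F1 | step 12 | (Z)-tert-butyl[(5-ethoxypent-4-en-2-ynyl)oxy]dimethylsilane | CCO/C=C\C#CCO[Si](C)(C)C(C)(C)C
F2 | step 12 | (5R,6S)-6-(ArCO2)-2-[(tert-butyldimethylsilyloxy)methyl]-3-[(Z)-2-ethoxyvinyl]-6-methyl-5-(triethylsilyloxy)cyclohex-2-en-1-one | CCO/C=C\C1=C(CO[Si](C)(C)C(C)(C)C)C(=O)[C@@](C)(OC(=O)c2c(C)cc(O[Si](C(C)C)(C(C)C)C(C)C)cc2OC)[C@H](O[Si](CC)(CC)CC)C1
F3 | step 12 | (5R,6S)-6-(ArCO2)-2-[(tert-butyldimethylsilyloxy)methyl]-6-methyl-3-(2-oxoethyl)-5-(triethylsilyloxy)cyclohex-2-en-1-one | O=CCC1=C(CO[Si](C)(C)C(C)(C)C)C(=O)[C@@](C)(OC(=O)c2c(C)cc(O[Si](C(C)C)(C(C)C)C(C)C)cc2OC)[C@H](O[Si](CC)(CC)CC)C1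
F4 | step 12 | (5R,6S)-6-(ArCO2)-2-[(tert-butyldimethylsilyloxy)methyl]-3-[(E)-2-hydroxypent-3-enyl]-6-methyl-5-(triethylsilyloxy)cyclohex-2-en-1-one (carbinol epimers) | C/C=C/C(O)CC1=C(CO[Si](C)(C)C(C)(C)C)C(=O)[C@@](C)(OC(=O)c2c(C)cc(O[Si](C(C)C)(C(C)C)C(C)C)cc2OC)[C@H](O[Si](CC)(CC)CC)C1
F5 | step 12 | (5R,6S)-6-(ArCO2)-2-[(tert-butyldimethylsilyloxy)methyl]-6-methyl-3-[(E)-2-oxopent-3-enyl]-5-(triethylsilyloxy)cyclohex-2-en-1-one | C/C=C/C(=O)CC1=C(CO[Si](C)(C)C(C)(C)C)C(=O)[C@@](C)(OC(=O)c2c(C)cc(O[Si](C(C)C)(C(C)C)C(C)C)cc2OC)[C@H](O[Si](CC)(CC)CC)C1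
F6 | step 12 | (5R,6S)-5-hydroxy-6-(4-hydroxy-2-methoxy-6-methylbenzoyloxy)-2-(hydroxymethyl)-6-methyl-3-[(E)-2-oxopent-3-enyl]cyclohex-2-en-1-one | C/C=C/C(=O)CC1=C(CO)C(=O)[C@@](C)(OC(=O)c2c(C)cc(O)cc2OC)[C@H](O)C1
F7 | step 7 | (2R,3S)-2-(ArCO2)-2-methyl-3-(triethylsilyloxy)cyclobutanone | O=C1[C@](C)(OC(=O)c2c(C)cc(O[Si](C(C)C)(C(C)C)C(C)C)cc2OC)[C@@H](O[Si](CC)(CC)CC)C1
F8 | step 16 | (5R,6S)-5-hydroxy-6-(4-hydroxy-2-methoxy-6-methylbenzoyloxy)-2-(hydroxymethyl)-6-methyl-3-[(1E,3E)-2-(pyrrolidin-1-yl)penta-1,3-dienyl]cyclohex-2-en-1-one | C/C=C/C(N2CCCC2)=C\C1=C(CO)C(=O)[C@@](C)(OC(=O)c2c(C)cc(O)cc2OC)[C@H](O)C1
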